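(The numbers of this flask belong to no real substance, and the outcome is calculated.)

A small charge of Z, 0.800 equiv, meets L in each of these flasks.

| flask | L | Z | temperature | time | remark |
|---|---|---|---|---|---|
| cedar | 0.20 M | 0.800 equiv (in portions, 2, over 6.0 min) | 40 °C | 8.0 min | first portion at the start, last at 6.0 min |
| oak | 0.20 M | 0.800 equiv (fed, over 6.0 min) | 40 °C | 8.0 min | all else is in the flask from the start; the feed brings no volume worth counting |
| elm | 0.20 M (fed, over 6.0 min) | 0.800 equiv |  | 8.0 min | the addition at 20 °C, then warmed to 40 °C; the feed brings no volume worth counting |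
| maple | 0.20 M (fed, over 6.0 min) | 0.800 equiv | 40 °C | 8.0 min | all else is in the flask from the start; the feed brings no volume worth counting |

    Z + Z.L.Z → J (k1 = 0.0613 M⁻¹ s⁻¹, Ea1 = 43.0 kJ mol⁻¹)
    L + Z.J → L.Z.J (k2 = 0.0565 M⁻¹ s⁻¹, Ea2 = 42.0 kJ mol⁻¹)
    L + Z → L.Z (k3 = 0.0208 M⁻¹ s⁻¹, Ea3 = 54.0 kJ mol⁻¹)
    Z + L.Z → Z.L.Z (k4 = 4.71 × 10⁻⁴ M⁻¹ s⁻¹, Ea4 = 81.0 kJ mol⁻¹)
    Z + J → Z.J (k5 = 3.84 × 10⁻⁴ M⁻¹ s⁻¹, Ea5 = 84.0 kJ mol⁻¹)
    (constants at 40 °C)

- percent here means L units held: one L.Z.J counts as two
- constants are those at 40 °C; use the activation energies for any other temperature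

- the flask that comes out highest in share of Z.J in Z.J plus L.Z.J, or "all alike" when all lie within 1.5 percentage points (cedar / oak / elm / maple / all alike)
- share of Z.J in Z.J plus L.Z.J at the end, cedar
- share of Z.J in Z.J plus L.Z.J at the end, oak
- share of Z.J in Z.J plus L.Z.J at the end, elm
- share of Z.J in Z.J plus L.Z.J at the end, maple

Which numbers must I know well? The constant 4.71 × 10⁻⁴ M⁻¹ s⁻¹ feeds the chain and lies far below the 0.0208 M⁻¹ s⁻¹ that makes L.Z, and 3.84 × 10⁻⁴ M⁻¹ s⁻¹ lies far below the 0.0565 M⁻¹ s⁻¹ with which L takes Z.J. Both act before the split into Z.J and L.Z.J, so in my reckoning an error in either scales the two together and the share hardly moves. The constant 0.0613 M⁻¹ s⁻¹ matters more: at the Z charge of 0.160 M it gives Z.L.Z a lifetime of 1.70 min, which delays J. The constant 0.0208 M⁻¹ s⁻¹ matters through how far L falls. The constant 0.0565 M⁻¹ s⁻¹ enters directly, so it has to be right.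

I take elm. Its step to Z.L.Z has a higher activation energy than the step to L.Z, so I count Z.J as born in the warm stretch of 2.00 min. With L.Z already present, Z.L.Z grows with time and J with its square, so I take the mean age of Z.J as 0.500 min, a quarter of that stretch. I replace the falling c(L) by its mean, the charge less half of what L + Z takes at its opening rate:

mean c(L) = 0.160 M

mean age = 0.500 min

drain time = 1.84 min

The drain time is the mean life of Z.J against L, one over 0.0565 M⁻¹ s⁻¹ times the mean c(L), a pseudo-first-order lifetime. The surviving fraction y is then the exponential of minus age over drain time, and each Z.J lost counts as two L units, so the share is y/(2 − y):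

y = 76.2%

share = 61.6%

A flask warm from the start has a mean age nearer 2.00 min, so I put elm first.

The forecast also says elm, with cedar 44%, oak 45%, elm 52% and maple 33%: the share “depends on how late in the run the slow chain through Z.L.Z and J delivers it”. On elm I stand 9.6 percentage points above it.

The simulation gives elm: cedar 47.3%, oak 45.9%, elm 59.1%, maple 35.0%.

In elm the mean age 0.500 min stands below the drain time 1.84 min, and the share 59.1% reads back as survivors of 74.3%, against my 76.2%. For the neighbour of elm with 0.34 M of L, the same steps give a mean c(L) of 0.225 M, a drain time of 1.31 min, survivors of 68.3% and a share of 51.9%, and that flask gives 46.4%.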